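**Plan**
- Retrosynthesis: the 2-oxopropyl ketone is traced back to an allyl group, the bridging CH2 to a ketone, and the benzene ring of chromone A (the 2-isopropyl-8-methoxy half) is then cut at C4a–C5 and C6–C7.
- Enabling feature: that benzene ring carries hydrogen only at C6 and C7 and methoxy at C8. C8 and C7 therefore map onto a 1-methoxyvinyl group on a finished 4-pyranone (which already holds O1, C2, C3, C4, C4a and C8a), and C5 and C6 onto an ethynyl ketone whose carbonyl carbon becomes the bridge.
- Forward order: the pyranone of fragment A (triketone cyclodehydration), then the pyranone ring of chromone B (oxalate condensation on phloroacetophenone), allyl by Stille coupling, the ynone via a Weinreb amide, then the benzene ring of chromone A by Diels–Alder/dehydrogenation, and last the end game (reduction, deoxygenation, Wacker oxidation).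
- Stereochemistry: the target has no stereocentre; the two transient ones (C4a of the cycloadduct, the carbinol carbon) arise as racemates and are erased.

Key step: step 10

Remark: compounds 1, 2, 7, 8, 13 and 16 are taken as purchasable; the side-chain ketone is carried as an allyl group because a dioxolane would be reduced by Et3SiH/acid in the deoxygenation step.

**Route**

Step 1
Reactants: 1 5-methylhexane-2,4-dione; 2 methyl 2,2-dimethoxypropanoate
Product: 3 8,8-dimethoxy-2-methylnonane-3,5,7-trione
Conditions: 1 (2 equiv), LiN(iPr)2 (LDA, 4 equiv), THF, −78 → 0 °C; then 2 (1 equiv), 0 °C → rt; aq. HCl work-up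
Reagents that add atoms: none
Why: Hauser-type Claisen acylation of a β-diketone dianion, whose second deprotonation takes place at the terminal methyl and not at the hindered isopropyl methine, so the non-enolisable ester is attacked by C1 and the 1,3,5-triketone should result.

Step 2
Reactants: 3 8,8-dimethoxy-2-methylnonane-3,5,7-trione
Product: 4 2-acetyl-6-isopropyl-4H-pyran-4-one
Conditions: conc. H2SO4, 0 °C → rt; poured onto ice
Reagents that add atoms: none
Why: Acid-catalysed cyclodehydration of a 1,3,5-triketone to the 2,6-disubstituted 4-pyranone (enol oxygen onto the far carbonyl, loss of water), with the liberated water and the quench hydrolysing the ketal to the acetyl group.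

Step 3
Reactants: 4 2-acetyl-6-isopropyl-4H-pyran-4-one
Product: 6 2-isopropyl-6-(1-methoxyvinyl)-4H-pyran-4-one, via dimethyl ketal 5 (not isolated)
Conditions: HC(OMe)3, TsOH·H2O (cat.), MeOH, 50 °C; K2CO3, evaporate; then TMSOTf (2.5 equiv), iPr2NEt (3 equiv), CH2Cl2, −20 °C → rt; aq. NaHCO3
Reagents that add atoms: trimethyl orthoformate COC(OC)OC; methanol CO
Why: Orthoformate ketalisation followed by Gassman-type TMSOTf/amine elimination of methanol, in which the oxocarbenium ion can lose a proton only from its methyl group and so should give the terminal methyl enol ether, the excess TMSOTf allowing for reversible silylation of the pyranone oxygen.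

Step 4
Reactants: 7 2,4,6-trihydroxyacetophenone; 8 diethyl oxalate
Product: 10 ethyl 5,7-dihydroxy-4-oxo-4H-chromene-2-carboxylate, via diketo ester 9 (not isolated)
Conditions: NaOEt (5 equiv), EtOH, reflux; then conc. HCl, EtOH, reflux
Reagents that add atoms: none
Why: Claisen condensation of the acetophenone methyl with oxalate followed by acid cyclodehydration, the classical chromone-2-carboxylate synthesis, made regiochemically unambiguous by the symmetric phloroglucinol ring.

Step 5
Reactants: 10 ethyl 5,7-dihydroxy-4-oxo-4H-chromene-2-carboxylate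
Product: 11 ethyl 5-hydroxy-7-(methoxymethoxy)-4-oxo-4H-chromene-2-carboxylate
Conditions: MOMCl (1.1 equiv), iPr2NEt, CH2Cl2/DMF, 0 °C → rt
Reagents that add atoms: chloromethyl methyl ether COCCl
Why: Selective O-alkylation of the more acidic, non-chelated 7-OH, the 5-OH being held back by its hydrogen bond to the C4 carbonyl as is usual for 5,7-dihydroxychromones.

Step 6
Reactants: 11 ethyl 5-hydroxy-7-(methoxymethoxy)-4-oxo-4H-chromene-2-carboxylate
Product: 12 ethyl 7-(methoxymethoxy)-4-oxo-5-{[(trifluoromethyl)sulfonyl]oxy}-4H-chromene-2-carboxylate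
Conditions: Tf2O, pyridine, CH2Cl2, 0 °C → rt
Reagents that add atoms: trifluoromethanesulfonic anhydride O=S(=O)(OS(=O)(=O)C(F)(F)F)C(F)(F)F
Why: O-sulfonylation of the chelated phenol by the strongly electrophilic anhydride, a standard way to 5-triflyloxychromones and flavones.

Step 7
Reactants: 12 ethyl 7-(methoxymethoxy)-4-oxo-5-{[(trifluoromethyl)sulfonyl]oxy}-4H-chromene-2-carboxylate; 13 allyltributylstannane
Product: 14 ethyl 5-allyl-7-(methoxymethoxy)-4-oxo-4H-chromene-2-carboxylate
Conditions: Pd(PPh3)4 (5 mol %), LiCl (3 equiv), 1,4-dioxane, 100 °C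
Reagents that add atoms: none
Why: Stille coupling of an aryl triflate, with oxidative addition to zerovalent palladium eased by the electron-poor ring and chloride, to install the allyl group that serves as a masked 2-oxopropyl chain inert to every later step.

Step 8
Reactants: 14 ethyl 5-allyl-7-(methoxymethoxy)-4-oxo-4H-chromene-2-carboxylate
Product: 15 5-allyl-N-methoxy-7-(methoxymethoxy)-N-methyl-4-oxo-4H-chromene-2-carboxamide
Conditions: MeNH(OMe)·HCl (1.5 equiv), iPrMgCl (3 equiv), THF, −20 °C (amide base preformed before 14 is added); aq. NH4Cl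
Reagents that add atoms: N,O-dimethylhydroxylamine hydrochloride CNOC.Cl
Why: Weinreb amide formation by aminolysis of the activated C2 ester with the magnesium amide, which is made first so that no free Grignard reagent meets the chromone.

Step 9
Reactants: 15 5-allyl-N-methoxy-7-(methoxymethoxy)-N-methyl-4-oxo-4H-chromene-2-carboxamide; 16 ethynylmagnesium bromide
Product: 17 1-[5-allyl-7-(methoxymethoxy)-4-oxo-4H-chromen-2-yl]prop-2-yn-1-one
Conditions: HC≡CMgBr (3 equiv), THF, −78 → −20 °C; inverse quench into cold aq. NaHSO4
Reagents that add atoms: none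
Why: Weinreb ketone synthesis, in which the chelated tetrahedral adduct releases the ethynyl ketone only on acidic quench (which also keeps the liberated amine from adding to the ynone) and the vinylogous-ester C4 carbonyl is too weak an electrophile to compete at low temperature.

Step 10
Reactants: 6 2-isopropyl-6-(1-methoxyvinyl)-4H-pyran-4-one; 17 1-[5-allyl-7-(methoxymethoxy)-4-oxo-4H-chromen-2-yl]prop-2-yn-1-one
Product: 19 5-{[5-allyl-7-(methoxymethoxy)-4-oxo-4H-chromen-2-yl]carbonyl}-2-isopropyl-8-methoxy-4H-chromen-4-one, via cyclohexadiene cycloadduct 18 (not isolated)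
Conditions: 6 (1.5 equiv), BHT (cat.), PhMe, 110 °C, sealed tube; then DDQ (2 equiv), rt → 60 °C
Reagents that add atoms: none
Why: A thermal [4+2] cycloaddition joins the pyranone C5=C6 bond and the 1-methoxyvinyl group of 6 (diene) to the ethynyl ketone of 17, forming C4a–C5 and C6–C7 of chromone A, after which DDQ takes hydride from C7 (allylic and next to the enol ether) and the acidic C4a–H is lost, turning the cyclohexa-1,4-diene 18 into the benzene ring. The closest known reaction type is the Diels–Alder reaction of 2-vinyl- and 2-styrylchromones with activated alkynes and alkenes followed by dehydrogenation to xanthones. The one new ring, the six-membered carbocycle of chromone A, closes by intermolecular [4+2] cycloaddition, and a stepwise Michael addition/ring closure at the polar extreme would give the same connectivity. The C4a stereocentre of 18 forms as a racemate and disappears on aromatisation, so no stereocontrol is needed. The step needs regioselectivity, secured because the methoxy group makes the CH2 terminus the most nucleophilic diene carbon (the pyranone terminus is deactivated by the C4 carbonyl) and this terminus bonds to the unsubstituted, electrophilic β-carbon of the ynone, placing the acyl group at C5 para to the methoxy group. It also needs chemoselectivity for the ynone over the chromone B C2=C3 bond and the allyl group, which follows from the much lower LUMO and the lack of substitution of the ethynyl ketone.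

Step 11
Reactants: 19 5-{[5-allyl-7-(methoxymethoxy)-4-oxo-4H-chromen-2-yl]carbonyl}-2-isopropyl-8-methoxy-4H-chromen-4-one
Product: 20 5-{[5-allyl-7-(methoxymethoxy)-4-oxo-4H-chromen-2-yl](hydroxy)methyl}-2-isopropyl-8-methoxy-4H-chromen-4-one (racemic)
Conditions: NaBH4, CeCl3·7H2O, MeOH/THF, −78 → −40 °C
Reagents that add atoms: none
Why: Luche reduction, in which the doubly conjugated bridging ketone is by far the most electrophilic carbonyl and is reduced 1,2 while both vinylogous-ester C4 carbonyls stay intact; the carbinol centre forms as a racemate without control and is removed in step 12.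

Step 12
Reactants: 20 5-{[5-allyl-7-(methoxymethoxy)-4-oxo-4H-chromen-2-yl](hydroxy)methyl}-2-isopropyl-8-methoxy-4H-chromen-4-one
Product: 21 5-[(5-allyl-7-hydroxy-4-oxo-4H-chromen-2-yl)methyl]-2-isopropyl-8-methoxy-4H-chromen-4-one
Conditions: Et3SiH (5 equiv), CF3CO2H/CH2Cl2 (1:3), 0 °C → rt
Reagents that add atoms: none
Why: Ionic hydrogenation, in which the benzylic cation is stabilised by the para C8 methoxy group of ring A and trapped by the silane, while the same acid cleaves the methoxymethyl ether and the monosubstituted allyl alkene is protonated too slowly to be reduced.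

Step 13
Reactants: 21 5-[(5-allyl-7-hydroxy-4-oxo-4H-chromen-2-yl)methyl]-2-isopropyl-8-methoxy-4H-chromen-4-one
Product: 22 7-hydroxy-2-[(2-isopropyl-8-methoxy-4-oxo-4H-chromen-5-yl)methyl]-5-(2-oxopropyl)-4H-chromen-4-one (target, CNP0592286.0)
Conditions: PdCl2 (10 mol %), CuCl (1 equiv), O2 (1 atm), DMF/H2O (7:1), rt
Reagents that add atoms: water O
Why: Tsuji–Wacker oxidation, in which Markovnikov hydroxypalladation of the terminal alkene by divalent palladium and β-hydride elimination give the methyl ketone, as is usual for allylarenes, and the meta-placed phenol cannot cyclise onto the alkene.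

**Compound list**
1 | 5-methylhexane-2,4-dione | CC(=O)CC(=O)C(C)C | starting material
2 | methyl 2,2-dimethoxypropanoate | COC(=O)C(C)(OC)OC | starting material
3 | 8,8-dimethoxy-2-methylnonane-3,5,7-trione | CC(C)C(=O)CC(=O)CC(=O)C(C)(OC)OC | intermediate
4 | 2-acetyl-6-isopropyl-4H-pyran-4-one | CC(=O)c1cc(=O)cc(C(C)C)o1 | intermediate
5 | 2-(1,1-dimethoxyethyl)-6-isopropyl-4H-pyran-4-one (not isolated) | COC(C)(OC)c1cc(=O)cc(C(C)C)o1 | intermediate
6 | 2-isopropyl-6-(1-methoxyvinyl)-4H-pyran-4-one | C=C(OC)c1cc(=O)cc(C(C)C)o1 | intermediate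
7 | 2,4,6-trihydroxyacetophenone | CC(=O)c1c(O)cc(O)cc1O | starting material
8 | diethyl oxalate | CCOC(=O)C(=O)OCC | starting material
9 | ethyl 2,4-dioxo-4-(2,4,6-trihydroxyphenyl)butanoate (not isolated) | CCOC(=O)C(=O)CC(=O)c1c(O)cc(O)cc1O | intermediate
10 | ethyl 5,7-dihydroxy-4-oxo-4H-chromene-2-carboxylate | CCOC(=O)c1cc(=O)c2c(O)cc(O)cc2o1 | intermediate
11 | ethyl 5-hydroxy-7-(methoxymethoxy)-4-oxo-4H-chromene-2-carboxylate | CCOC(=O)c1cc(=O)c2c(O)cc(OCOC)cc2o1 | intermediate
12 | ethyl 7-(methoxymethoxy)-4-oxo-5-{[(trifluoromethyl)sulfonyl]oxy}-4H-chromene-2-carboxylate | CCOC(=O)c1cc(=O)c2c(OS(=O)(=O)C(F)(F)F)cc(OCOC)cc2o1 | intermediate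
13 | allyltributylstannane | C=CC[Sn](CCCC)(CCCC)CCCC | starting material
14 | ethyl 5-allyl-7-(methoxymethoxy)-4-oxo-4H-chromene-2-carboxylate | CCOC(=O)c1cc(=O)c2c(CC=C)cc(OCOC)cc2o1 | intermediate
15 | 5-allyl-N-methoxy-7-(methoxymethoxy)-N-methyl-4-oxo-4H-chromene-2-carboxamide | CON(C)C(=O)c1cc(=O)c2c(CC=C)cc(OCOC)cc2o1 | intermediate
16 | ethynylmagnesium bromide | C#C[Mg]Br | starting material
17 | 1-[5-allyl-7-(methoxymethoxy)-4-oxo-4H-chromen-2-yl]prop-2-yn-1-one | C#CC(=O)c1cc(=O)c2c(CC=C)cc(OCOC)cc2o1 | intermediate
18 | 5-{[5-allyl-7-(methoxymethoxy)-4-oxo-4H-chromen-2-yl]carbonyl}-2-isopropyl-8-methoxy-4a,7-dihydro-4H-chromen-4-one (racemic, not isolated) | COC1=C2OC(C(C)C)=CC(=O)C2C(C(=O)c2cc(=O)c3c(CC=C)cc(OCOC)cc3o2)=CC1 | intermediate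
19 | 5-{[5-allyl-7-(methoxymethoxy)-4-oxo-4H-chromen-2-yl]carbonyl}-2-isopropyl-8-methoxy-4H-chromen-4-one | COc1ccc(C(=O)c2cc(=O)c3c(CC=C)cc(OCOC)cc3o2)c2c(=O)cc(C(C)C)oc12 | intermediate
20 | 5-{[5-allyl-7-(methoxymethoxy)-4-oxo-4H-chromen-2-yl](hydroxy)methyl}-2-isopropyl-8-methoxy-4H-chromen-4-one (racemic) | COc1ccc(C(O)c2cc(=O)c3c(CC=C)cc(OCOC)cc3o2)c2c(=O)cc(C(C)C)oc12 | intermediate
21 | 5-[(5-allyl-7-hydroxy-4-oxo-4H-chromen-2-yl)methyl]-2-isopropyl-8-methoxy-4H-chromen-4-one | COc1ccc(Cc2cc(=O)c3c(CC=C)cc(O)cc3o2)c2c(=O)cc(C(C)C)oc12 | intermediate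
22 | 7-hydroxy-2-[(2-isopropyl-8-methoxy-4-oxo-4H-chromen-5-yl)methyl]-5-(2-oxopropyl)-4H-chromen-4-one | COc1ccc(Cc2cc(=O)c3c(CC(C)=O)cc(O)cc3o2)c2c(=O)cc(C(C)C)oc12 | target

**Count**
Total steps: 13. Longest linear sequence: 10 steps (steps 4–13, from 7 to 22); the fragment A branch (steps 1–3) joins at step 10.

**Steps most likely to fail**

Step 10 (Diels–Alder/dehydrogenation). The cycloaddition may be slow because the pyranone double bond is a reluctant diene component. The acid- and heat-sensitive methyl enol ether could then hydrolyse or oligomerise, and the terminal ynone polymerise, before the two meet. The fallback sets out from 4 and changes the diene to one made under basic conditions in a single step, sturdy enough to be used in large excess and at higher temperature. TBSOTf and Et3N in CH2Cl2 at 0 °C should convert 4 into 2-[1-(tert-butyldimethylsilyloxy)vinyl]-6-isopropyl-4H-pyran-4-one F1. Heating F1 with 17 in PhMe or o-xylene should give 5-{[5-allyl-7-(methoxymethoxy)-4-oxo-4H-chromen-2-yl]carbonyl}-8-(tert-butyldimethylsilyloxy)-2-isopropyl-4a,7-dihydro-4H-chromen-4-one F2. DDQ in the same pot should aromatise F2 to 5-{[5-allyl-7-(methoxymethoxy)-4-oxo-4H-chromen-2-yl]carbonyl}-8-(tert-butyldimethylsilyloxy)-2-isopropyl-4H-chromen-4-one F3. CsF and MeI in DMF then exchange the silyl group for methyl in one operation, and the route is rejoined at 19.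

Step 12 (ionic deoxygenation). Ionisation of the carbinol may be sluggish because the cation is flanked by the electron-poor chromone B and by a chromone A whose carbonyl is protonated in the acid. Forcing conditions could bring proton-induced cyclisation of the allyl group onto the peri C4 carbonyl, or reduction of a pyrylium-type ion. The fallback sets out from 20 and removes the hydroxyl by a radical path that needs no cation. 1,1'-Thiocarbonyldiimidazole and DMAP in ClCH2CH2Cl at 60 °C should give O-{[5-allyl-7-(methoxymethoxy)-4-oxo-4H-chromen-2-yl](2-isopropyl-8-methoxy-4-oxo-4H-chromen-5-yl)methyl} 1H-imidazole-1-carbothioate F4. Bu3SnH and AIBN in PhMe at 80 °C (Barton–McCombie deoxygenation) should convert F4 into 5-{[5-allyl-7-(methoxymethoxy)-4-oxo-4H-chromen-2-yl]methyl}-2-isopropyl-8-methoxy-4H-chromen-4-one F5. HCl in MeOH/THF at 50 °C then removes the methoxymethyl group, and the route is rejoined at 21.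

Step 3 (enol ether formation). Silylation of the basic pyranone oxygen by TMSOTf may suppress ionisation of the neighbouring ketal, so that elimination stalls, and the enol ether may hydrolyse back to 4 on work-up. The fallback sets out from 4 and makes the C–O bond by enolate O-alkylation. KN(SiMe3)2 in THF/DMPU at −78 °C followed by MeOTf (1.0 equiv) should methylate the potassium enolate on oxygen and deliver 6 directly. The acetyl methyl is more acidic than the isopropyl methine, and the hard electrophile in a dipolar medium favours O- over C-methylation. No new compound arises (F0), and the route is rejoined at 6.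

**Further compounds**
F1 | step 10 | 2-[1-(tert-butyldimethylsilyloxy)vinyl]-6-isopropyl-4H-pyran-4-one | C=C(O[Si](C)(C)C(C)(C)C)c1cc(=O)cc(C(C)C)o1
F2 | step 10 | 5-{[5-allyl-7-(methoxymethoxy)-4-oxo-4H-chromen-2-yl]carbonyl}-8-(tert-butyldimethylsilyloxy)-2-isopropyl-4a,7-dihydro-4H-chromen-4-one (racemic) | CC(C)(C)[Si](C)(C)OC1=C2OC(C(C)C)=CC(=O)C2C(C(=O)c2cc(=O)c3c(CC=C)cc(OCOC)cc3o2)=CC1
F3 | step 10 | 5-{[5-allyl-7-(methoxymethoxy)-4-oxo-4H-chromen-2-yl]carbonyl}-8-(tert-butyldimethylsilyloxy)-2-isopropyl-4H-chromen-4-one | CC(C)(C)[Si](C)(C)Oc1ccc(C(=O)c2cc(=O)c3c(CC=C)cc(OCOC)cc3o2)c2c(=O)cc(C(C)C)oc12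
F4 | step 12 | O-{[5-allyl-7-(methoxymethoxy)-4-oxo-4H-chromen-2-yl](2-isopropyl-8-methoxy-4-oxo-4H-chromen-5-yl)methyl} 1H-imidazole-1-carbothioate (racemic) | COc1ccc(C(OC(=S)n2ccnc2)c2cc(=O)c3c(CC=C)cc(OCOC)cc3o2)c2c(=O)cc(C(C)C)oc12
F5 | step 12 | 5-{[5-allyl-7-(methoxymethoxy)-4-oxo-4H-chromen-2-yl]methyl}-2-isopropyl-8-methoxy-4H-chromen-4-one | COc1ccc(Cc2cc(=O)c3c(CC=C)cc(OCOC)cc3o2)c2c(=O)cc(C(C)C)oc12
F0 | step 3 | none | none
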